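## The problem

Atom labels used throughout: ring C = C1 (O-bearing CH), C2 (CH2), C3 (C(OH)CH3), C4, C5; ring B (γ-lactone) = O, C6 (C=O), C7, C5, C1; ring A (cyclohexene) = C4, C5, C7, C8 (=CH), C9, C10; ring D = C10 (spiro), C11 (CH2), C12 (C=O), C13 (CH2), C14 (CHOH); C15 = side-chain CH on C9. The β face is the face of ring C that carries H1, H4, H5 and the C3 methyl group.

The target 31 has a cyclopentane (ring C) cis-fused to a γ-lactone (ring B) and to a cyclohexene (ring A), so that C5 is a methine common to three rings. Rings A and B are trans-fused across C5–C7, and a 3-hydroxycyclopentanone (ring D) is spiro-linked at the quaternary carbon C10, which lies between C4 and the alkene carbon C9. Eight stereocentres have to be set: C1, C3, C4, C5, C7 and C10 are contiguous, C14 is next to C10, and C15 is an acyclic, doubly allylic CH. C1 can be bought and can direct C5 (tethered delivery) and C7 (attack on the convex face of the cis-bicyclooctane). The bowl formed by rings A to C should then decide the faces at C10, C4 and C3, whereas C15 is too remote from the ring centres and needs reagent control. Several groups are fragile: the β-hydroxy ketone of ring D dehydrates; every intermediate with a C3 ketone is a β-acyloxy ketone that loses the lactone carboxylate by E1cB with base; H7 is allylic and α to the lactone carbonyl; and a methyl ester sits beside the lactone. The enabling feature is that C10 bears the carbinol carbon C14 and is β to C3, a tertiary carbinol that is a masked ketone. The unit C14(OH)–C10–C4–C3(=O) is what addition of a ketyl to the β-carbon of a C3 enone (C4=C10) leaves behind, so the C10–C14 bond, the quaternary centre and ring D can be formed in one reductive step.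

## Retrosynthesis

**Late unmasking (31 ⇐ 30 ⇐ 29).** No skeletal bond is cut. The ring D ketone is kept as a 1,3-dithiane and O3 and O14 as triethylsilyl ethers until the end, because the free β-hydroxy ketone would not survive the enolate and palladium steps. The forward steps must be non-basic: fluoride under acidic buffering, then alkylative dithiane hydrolysis.

**C15–isopropenyl bond (29 ⇐ 27 + 28).** Adding the isopropenyl group to the ring dienoate 27 is preferred to the neighbouring cut, in which a ring alkenylboron reagent would add to methyl 4-methylpenta-2,4-dienoate. That acceptor has an unhindered terminal CH2 and invites 1,6-addition, whereas in 27 the remote C8=C9 bond is trisubstituted and flanked by the quaternary C10. The precursor loses the only stereocentre that the rings cannot control, so the forward reaction must be catalyst-controlled.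

**C9–C15 bond (27 ⇐ 25 + 26; 25 ⇐ 24 ⇐ 23).** A Heck reaction of enol triflate 25 with methyl acrylate 26 builds the dienoate. The triflate comes from ketone 24, which can enolise only towards C8 because C10 is quaternary, and 24 from the dioxolane 23. This cut is chosen over coupling a preformed sp3 side chain, which would require a secondary allylic organometallic. The forward steps must not move the C8=C9 double bond into conjugation with C6.

**C3–methyl bond (23 ⇐ 22 ⇐ 21).** The tertiary carbinol is cut back to the C3 ketone of 21. The ketone is enolisable and β-acyloxy, so a non-basic organocerium reagent is needed, and it must attack the convex β face. O3 is silylated before C9 is unmasked because the α hydroxyl lies 1,3-diaxial to C9 and would form a bridged hemiketal.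

**C10–C14 bond (21 ⇐ 20), the key cut.** Cutting ring D at the spiro carbon removes one ring, the quaternary centre and three stereocentres (C10, C14, C4) and leaves the flat tricyclic enone aldehyde 20. Cutting C10–C11 instead would demand alkylation at a neopentyl centre, and cutting C4–C10 would lose the enone that makes C10 electrophilic. The forward reaction must form the ketyl in the presence of the enone and deliver it to the face of C10 that carries H5.

**C4=C10 bond (20 ⇐ 19 ⇐ 18 ⇐ 17 ⇐ 16).** Ring A is opened by a retro-aldol condensation to diketone 17, whose C3 ketone is masked in 16. Only C4 can reach the C10 carbonyl through a six-membered ring, so regiochemistry is not an issue. The forward reaction must run under acid, where loss of the lactone carboxylate from the β-acyloxy ketone is reversible.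

**C12–S and C10–C11 bonds (16 ⇐ 15 ⇐ 11 + 13; 13 ⇐ 12).** The β-keto dithiane is the double thiol adduct of ynone 15, which is cut at the acyl–alkynyl bond into acid 11 and alkyne 13. This places the sulfur mask on C12 and leaves the C10 ketone free in one step. Alkylating a dithiane anion with a neopentyl electrophile would be the alternative and is not viable in the presence of the lactone.

**C7–C8 bond (11 ⇐ 10 ⇐ 9 ⇐ 8 ⇐ 6 + 7).** The three-carbon unit C8–C9–C10 is introduced by exo alkylation of the lactone enolate of 6 with benzyl 2-(bromomethyl)acrylate 7. A direct alkylation with an α-ketal halide would be shorter on paper but is a neopentyl SN2 reaction. The acrylate is a fast SN2′ electrophile whose alkene is later ozonised to the C9 ketone and whose ester becomes C10. The forward alkylation must occur trans to C4, which sets C7.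

**C5–C7 bond (6 ⇐ 5 ⇐ 4 ⇐ 3 ⇐ 1 + 2).** Ring B is cut at C5–C7, leading to the bromoacetal 3 of (R)-4-hydroxycyclopentenone 1 and ethyl vinyl ether 2. A radical closure is chosen over a base-mediated Michael addition of an acyl-tethered nucleophile, because 4-acyloxycyclopentenones eliminate with base. The tether guarantees the cis fusion, so C1 sets C5.

## Roads not taken

**Alternative 1: Ireland–Claisen ring contraction.** The cut is the C4–C10 bond. In the forward direction the silyl ketene acetal of a six-membered lactone, whose ring oxygen is allylic to an alkylidene-cyclopentane, would rearrange to the spiro cyclohexene carboxylic acid A1. Its merits are real: the quaternary centre and C4 arise in a concerted, stereospecific event, the C8=C9 alkene appears in its final place, and C9 already carries the C15 carbon as a silyloxymethyl group, so no enol triflate is needed. In this respect it is better than the chosen plan. Its weak points for this target are that the configuration at C10 depends on the geometry of a tetrasubstituted alkylidene-cyclopentane that differs on its two sides only at remote C14, and that the lactone forces a boat transition state. After A1, ring C still has to be built from the C4 carboxyl and the C5 acetal with an extra carbon for C2, ring B has to be made from the C7 benzyloxymethyl group, and the C3 carbinol has to be installed. The chosen plan sets against it that rings A to C and four stereocentres come in few operations from the chiral pool under substrate control, and that the spiro centre is then formed on a rigid, facially biased tricycle.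

**Alternative 2: transposed-alkene intramolecular Diels–Alder reaction.** The cuts are C9–C10 and C4–C5. A tethered 2-silyloxydiene would add to an alkylidene ene-dione of ring D and give the spiro hydrindanone silyl enol ether A2. In bond economy it is superior to the chosen key step: two carbon–carbon bonds, rings A and C, the quaternary centre and two further stereocentres form at once, and the route is convergent. The weak points are three. The cycloaddition substrate would have no stereocentre, so absolute configuration would need a chiral catalyst. The alkene ends at C7=C8 as an enol ether, so C7 must still receive the lactone carbonyl carbon with control of H7, and C9 arrives as an unfunctionalised CH2 that must later carry the side chain. The C1 and C14 carbonyl groups must each be reduced with the right facial sense. The chosen plan forms fewer bonds in its key step but starts with C1, C6 and C7 at the correct oxidation level and configuration and keeps a carbonyl handle at C9.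

**Alternative 3: crossed De Mayo ring switch.** The cuts are C5–C7 and C3–C4. Irradiation of an enolised six-membered keto-lactone bearing a tethered alkene would give a crossed [2+2] adduct whose retro-aldol opening delivers the bicyclic keto-lactone A3 with ring D already attached at C4. It builds rings B and C in one step, where the chosen plan needs three, and it avoids the late radical construction of the quaternary centre. Against it stand the uncertain crossed versus straight regiochemistry of the photocycloaddition and the need to control C4 and C5 relative to a preformed quaternary C10 and C14 on a freely rotating chain. The ring A closure that would follow is also problematic: a Claisen-type closure of the acetate arm onto C7 puts the oxygen on C8 instead of C9 and would have to run with base on a β-acyloxy ketone. The chosen plan closes ring A by an acid-mediated aldol reaction that leaves the handle on C9, and sets C10 and C14 last on a rigid scaffold.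

Key step: step 15

Remark: 3 and 4 are carried as mixtures of epimers at the acetal carbon, which becomes the lactone carbonyl C6 in step 3.
Remark: (R)-BINAP in step 21 is assigned from the usual enantioface model for (E)-enoates; it has to deliver the isopropenyl group to the Re face of C15 in 27.
Remark: 7, 12, 26 and 28 are taken as catalogue chemicals.

## Steps

Step 1
Reactants: 1 (R)-4-hydroxycyclopent-2-en-1-one; 2 ethyl vinyl ether
Product: 3 (4R)-4-(2-bromo-1-ethoxyethoxy)cyclopent-2-en-1-one
Conditions: NBS, CH2Cl2, −40 to 0 °C
Reagents that add atoms: N-bromosuccinimide, O=C1CCC(=O)N1Br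
Why: Haloetherification: NBS turns the enol ether 2 into a bromo-oxocarbenium ion that the hydroxyl of 1 captures, giving the mixed bromoacetal without base and without touching the C1 stereocentre.

Step 2
Reactants: 3 bromoacetal
Product: 4 (1R,5S)-3-ethoxy-2-oxabicyclo[3.3.0]octan-7-one
Conditions: Bu3SnH, AIBN (cat.), PhH, 80 °C, slow addition
Reagents that add atoms: none
Why: Ueno–Stork radical cyclisation: the primary radical adds 5-exo-trig to the enone β-carbon C5, the tether from O1 allows only the cis ring fusion so C1 sets C5, and the C4 α-keto radical is reduced by Bu3SnH.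

Step 3
Reactants: 4 keto lactol ether
Product: 5 (1R,5R)-2-oxabicyclo[3.3.0]octane-3,7-dione
Conditions: CrO3, H2SO4, acetone/H2O, 0 °C to rt
Reagents that add atoms: water, O
Why: Jones oxidation of a lactol ether: aqueous acid hydrolyses the acetal and hexavalent chromium oxidises the lactol to the γ-lactone; under acid the β-acyloxy ketone does not eliminate and no stereocentre is touched.

Step 4
Reactants: 5 keto lactone
Product: 6 (1R,5R)-7,7-(ethylenedioxy)-2-oxabicyclo[3.3.0]octan-3-one
Conditions: ethylene glycol, TsOH·H2O (cat.), PhH, reflux, Dean–Stark
Reagents that add atoms: ethylene glycol, OCCO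
Why: Acid-catalysed ketalisation masks the C3 ketone so that the lactone can be deprotonated in step 5 without E1cB loss of the C1 carboxylate.

Step 5
Reactants: 6 ketal lactone; 7 benzyl 2-(bromomethyl)acrylate
Product: 8 ketal lactone with a 2-(benzyloxycarbonyl)prop-2-en-1-yl group at C7 (H7 trans to H5)
Conditions: LiN(iPr)2, THF, −78 °C; then 7, −78 to −40 °C
Reagents that add atoms: none
Why: Lactone enolate alkylation by addition–elimination (SN2′) on the 2-(bromomethyl)acrylate: the electrophile enters on the convex face of the cis-bicyclooctane, trans to C4, which fixes C7; the acrylate supplies C8, C9 and C10.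

Step 6
Reactants: 8 acrylate
Product: 9 α-keto benzyl ester (C9 ketone)
Conditions: O3, CH2Cl2, −78 °C; then Me2S, −78 °C to rt
Reagents that add atoms: ozone, [O-][O+]=O
Why: Ozonolysis of the only alkene, a 1,1-disubstituted acrylate, with reductive work-up converts C9 into a ketone; the benzyl ester is not attacked at −78 °C.

Step 7
Reactants: 9 α-keto ester
Product: 10 bis-ketal benzyl ester (C9 dioxolane)
Conditions: (TMSOCH2)2, TMSOTf (5 mol %), CH2Cl2, −78 to −20 °C
Reagents that add atoms: 1,2-bis(trimethylsilyloxy)ethane, C[Si](C)(C)OCCO[Si](C)(C)C
Why: Noyori ketalisation: the activated α-keto carbonyl is converted to its dioxolane under aprotic, low-temperature conditions that leave the benzyl ester, the lactone and the C3 ketal in place.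

Step 8
Reactants: 10 benzyl ester
Product: 11 bis-ketal carboxylic acid (C10 as CO2H)
Conditions: H2 (1 atm), Pd/C, EtOAc, rt
Reagents that add atoms: none
Why: Hydrogenolysis of the benzyl ester frees the acid under neutral conditions; ketals and lactone are inert and no alkene or sulfur is present yet.

Step 9
Reactants: 12 but-3-yn-1-ol
Product: 13 tert-butyl(but-3-yn-1-yloxy)diphenylsilane
Conditions: TBDPSCl, imidazole, CH2Cl2, 0 °C to rt
Reagents that add atoms: tert-butyl(chloro)diphenylsilane, CC(C)(C)[Si](Cl)(c1ccccc1)c1ccccc1
Why: Standard silylation of a primary alcohol; the acid-stable TBDPS ether carries O14 through step 12.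

Step 10
Reactants: 11 carboxylic acid; 13 silyl alkyne
Product: 15 ynone (C10 ketone joined to C11≡C12), via acid chloride 14 (not isolated)
Conditions: 1-chloro-N,N,2-trimethylprop-1-en-1-amine, CH2Cl2, 0 °C; then 13, PdCl2(PPh3)2 (2 mol %), CuI (4 mol %), Et3N, THF, rt
Reagents that add atoms: 1-chloro-N,N,2-trimethylprop-1-en-1-amine (Ghosez reagent), CC(C)=C(Cl)N(C)C (chlorine present only in 14)
Why: The neutral Ghosez reagent makes the acid chloride without acid that could open the ketals, and an acyl Sonogashira coupling forms the C10–C11 bond; the C3 ketal keeps the system stable to Et3N.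

Step 11
Reactants: 15 ynone
Product: 16 β-keto dithiane (C12 as 1,3-dithiane)
Conditions: HS(CH2)3SH, NaOMe (0.3 equiv), MeOH/CH2Cl2, −10 °C to rt
Reagents that add atoms: propane-1,3-dithiol, SCCCS
Why: Double conjugate addition of a 1,3-dithiol to an ynone: the first thiolate adds to C12 and the second closes the dithiane on the β-thio enone, masking the ring D ketone while the C10 ketone stays free.

Step 12
Reactants: 16 β-keto dithiane
Product: 18 tricyclic enone lactone (C4=C10), via diketone 17 (not isolated)
Conditions: TsOH·H2O (0.2 equiv), acetone/H2O 20:1, 40 °C; then PhMe, 4 Å MS, 80 °C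
Reagents that add atoms: water, O
Why: Selective ketal hydrolysis then acid-catalysed intramolecular aldol condensation: the C3 dioxolane hydrolyses much faster than the C9 dioxolane, whose oxocarbenium ion is destabilised by the adjacent C10 carbonyl; only C4 can reach the C10 ketone through a six-membered ring, and dehydration gives the tetrasubstituted enone; acid is used because loss of the lactone carboxylate is then reversible.

Step 13
Reactants: 18 silyl ether
Product: 19 tricyclic enone alcohol
Conditions: HF·pyridine, pyridine, THF, 0 °C to rt
Reagents that add atoms: none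
Why: Desilylation with buffered HF frees the primary alcohol without basic fluoride, which would open ring B by E1cB elimination.

Step 14
Reactants: 19 alcohol
Product: 20 tricyclic enone aldehyde
Conditions: Dess–Martin periodinane, NaHCO3, CH2Cl2, 0 °C to rt
Reagents that add atoms: none
Why: Dess–Martin oxidation gives the aldehyde under buffered, non-basic conditions compatible with the dithiane and the β-acyloxy enone; the crude aldehyde is used directly.

Step 15
Reactants: 20 enone aldehyde
Product: 21 tetracyclic hydroxy ketone (ring D closed)
Conditions: SmI2 (2.5 equiv), t-BuOH (5 equiv), THF, −78 to −40 °C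
Reagents that add atoms: none
Why: Electron transfer from divalent samarium to the aldehyde gives a ketyl that adds 5-exo-trig to C10, the β-carbon of the C3 enone, forming the C10–C14 bond and ring D; a second electron converts the C4 α-keto radical into the trivalent samarium enolate, which t-BuOH protonates (initial reduction of the enone would lead through its β-carbon to the same bond). The closest known reaction type is the SmI2 ketyl–olefin cyclisation onto β,β-disubstituted enones and enoates, which tolerates a fully substituted acceptor carbon because the transition state is early. Only the five-membered ring can form, since attack at C4 would be 6-endo onto the α-carbon of the enone. C10: the ketyl approaches the enone face that carries H5, because the other face is covered by ring B, so C14 ends β and C11 α. C14: the samarium-bound oxygen turns away from C4 and towards the C9 dioxolane (repulsion from the developing enolate, reinforced by chelation of samarium by a ketal oxygen), which puts the hydroxyl anti to C4. C4: the enolate is protonated on the convex β face, giving the cis A/C fusion, which is also the more stable one. The step needs ketyl formation and ring closure to outrun reduction of the enone and loss of the allylic ketal oxygen; low temperature, the absence of HMPA and the fast 5-exo closure serve this.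

Step 16
Reactants: 21 hydroxy ketone
Product: 22 diol (C3 tertiary carbinol, methyl β)
Conditions: MeLi, CeCl3 (MeCeCl2, 4 equiv), THF, −78 °C
Reagents that add atoms: methyllithium, [Li]C
Why: Organocerium (Imamoto) addition: weakly basic MeCeCl2 adds to the enolisable β-acyloxy ketone without enolisation or attack on the lactone, from the convex β face anti to C10, giving the α-hydroxyl and β-methyl of the target; one equivalent is consumed by the C14 hydroxyl.

Step 17
Reactants: 22 diol
Product: 23 bis(triethylsilyl) ether
Conditions: TESOTf (3 equiv), 2,6-lutidine, CH2Cl2, −78 to 0 °C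
Reagents that add atoms: triethylsilyl trifluoromethanesulfonate, CC[Si](CC)(CC)OS(=O)(=O)C(F)(F)F
Why: Silyl triflate silylation of both hydroxyls; capping O3, which lies 1,3-diaxial to C9, prevents a bridged hemiketal when the C9 ketone is released, and O14 must be masked before enolate chemistry.

Step 18
Reactants: 23 bis-silyl ether
Product: 24 C9 ketone
Conditions: PPTS (0.3 equiv), acetone/H2O 10:1, 50 °C
Reagents that add atoms: water, O
Why: Mild acid hydrolysis of the dioxolane, which is no longer deactivated now that C10 is sp3; the hindered triethylsilyl ethers and the dithiane tolerate PPTS.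

Step 19
Reactants: 24 ketone
Product: 25 C9 enol triflate (C8=C9)
Conditions: KN(SiMe3)2 (1.1 equiv), THF, −78 °C; then PhNTf2, −78 to −20 °C
Reagents that add atoms: N-phenylbis(trifluoromethanesulfonimide), O=S(=O)(N(c1ccccc1)S(=O)(=O)C(F)(F)F)C(F)(F)F
Why: Kinetic enolate formation and O-sulfonylation: C10 is quaternary, so the ketone enolises only towards C8 and a single enol triflate results; H7 of the lactone is far less acidic than the ketone α-protons.

Step 20
Reactants: 25 enol triflate; 26 methyl acrylate
Product: 27 (E)-dienoate
Conditions: Pd(OAc)2 (10 mol %), PPh3 (20 mol %), Et3N, DMF, 70 °C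
Reagents that add atoms: none
Why: Mizoroki–Heck reaction of a cycloalkenyl triflate: oxidative addition, insertion of the acrylate and β-hydride elimination form the C9–C15 bond and the (E)-enoate.

Step 21
Reactants: 27 dienoate; 28 isopropenylboronic acid pinacol ester
Product: 29 side-chain adduct (C15 S), bis-silyl ether dithiane
Conditions: [Rh(OH)((R)-binap)]2 (5 mol % Rh), KOH (0.3 equiv), dioxane/H2O 10:1, 45 °C
Reagents that add atoms: none
Why: Hayashi–Miyaura asymmetric 1,4-addition: the isopropenylrhodium species inserts the α,β-double bond of the enoate (the remote C8=C9 bond is trisubstituted and flanked by C10, so 1,6-addition is disfavoured) and the oxa-π-allyl complex is protonated; (R)-BINAP directs addition to the Re face of C15 under catalyst control.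

Step 22
Reactants: 29 bis-silyl ether
Product: 30 diol dithiane
Conditions: HF·pyridine, pyridine, THF, 0 °C to rt
Reagents that add atoms: none
Why: Buffered HF removes both triethylsilyl ethers under mildly acidic conditions that leave the lactone, the methyl ester and the alkenes alone.

Step 23
Reactants: 30 diol dithiane
Product: 31 CNP0255095.1
Conditions: MeI (excess), CaCO3, MeCN/H2O 9:1, 45 °C
Reagents that add atoms: water, O
Why: Alkylative dithiane hydrolysis: S-methylation and hydrolysis of the sulfonium ion, buffered by CaCO3, release the C12 ketone under neutral conditions, so the β-hydroxy ketone of ring D does not dehydrate and the alkenes are untouched.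

## Compound list

1 | (R)-4-hydroxycyclopent-2-en-1-one | O=C1C[C@@H](O)C=C1 | starting material
2 | ethyl vinyl ether | C=COCC | starting material
3 | (4R)-4-(2-bromo-1-ethoxyethoxy)cyclopent-2-en-1-one, both acetal epimers | O=C1C[C@@H](OC(CBr)OCC)C=C1 | intermediate
4 | (1R,5S)-3-ethoxy-2-oxabicyclo[3.3.0]octan-7-one, cis-fused, both acetal epimers | O=C1C[C@H]2OC(OCC)C[C@H]2C1 | intermediate
5 | (1R,5R)-2-oxabicyclo[3.3.0]octane-3,7-dione, cis-fused keto lactone | O=C1C[C@H]2OC(=O)C[C@H]2C1 | intermediate
6 | (1R,5R)-7,7-(ethylenedioxy)-2-oxabicyclo[3.3.0]octan-3-one, C3 ketal lactone | O1CCOC12C[C@H]3OC(=O)C[C@H]3C2 | intermediate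
7 | benzyl 2-(bromomethyl)acrylate | C=C(CBr)C(=O)OCc1ccccc1 | starting material
8 | ketal lactone 6 bearing at C7, on the convex face (H7 trans to H5), a 2-(benzyloxycarbonyl)prop-2-en-1-yl group | O1CCOC12C[C@H]3OC(=O)[C@H](CC(=C)C(=O)OCc4ccccc4)[C@H]3C2 | intermediate
9 | α-keto benzyl ester: C8H2–C9(=O)–C10O2Bn on C7 of the ketal lactone | O1CCOC12C[C@H]3OC(=O)[C@H](CC(=O)C(=O)OCc4ccccc4)[C@H]3C2 | intermediate
10 | bis-ketal benzyl ester (C3 and C9 as dioxolanes) | O1CCOC12C[C@H]3OC(=O)[C@H](CC4(OCCO4)C(=O)OCc5ccccc5)[C@H]3C2 | intermediate
11 | bis-ketal carboxylic acid (C10 as CO2H) | O1CCOC12C[C@H]3OC(=O)[C@H](CC4(OCCO4)C(=O)O)[C@H]3C2 | intermediate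
12 | but-3-yn-1-ol | C#CCCO | starting material
13 | tert-butyl(but-3-yn-1-yloxy)diphenylsilane | C#CCCO[Si](c1ccccc1)(c1ccccc1)C(C)(C)C | intermediate
14 | acid chloride of 11 | O1CCOC12C[C@H]3OC(=O)[C@H](CC4(OCCO4)C(Cl)=O)[C@H]3C2 | intermediate
15 | ynone: C10 ketone joined to C11≡C12–C13H2–C14H2–OTBDPS | O1CCOC12C[C@H]3OC(=O)[C@H](CC4(OCCO4)C(=O)C#CCCO[Si](c5ccccc5)(c6ccccc6)C(C)(C)C)[C@H]3C2 | intermediate
16 | β-keto dithiane: C10 ketone, C12 as 1,3-dithiane, C3 and C9 as dioxolanes | O1CCOC12C[C@H]3OC(=O)[C@H](CC4(OCCO4)C(=O)CC5(SCCCS5)CCO[Si](c6ccccc6)(c7ccccc7)C(C)(C)C)[C@H]3C2 | intermediate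
17 | diketone: free C3 and C10 ketones, C9 dioxolane, C12 dithiane | O=C1C[C@H]2OC(=O)[C@H](CC3(OCCO3)C(=O)CC4(SCCCS4)CCO[Si](c5ccccc5)(c6ccccc6)C(C)(C)C)[C@H]2C1 | intermediate
18 | tricyclic enone lactone (rings A, B, C; C4=C10 enone; H1 and H5 cis, H7 trans to H5), C10 chain CH2–C(dithiane)–CH2–CH2–OTBDPS | CC(C)(C)[Si](c1ccccc1)(c1ccccc1)OCCC1(SCCCS1)CC2=C3C(=O)C[C@H]4OC(=O)[C@H](CC25OCCO5)[C@@H]34 | intermediate
19 | tricyclic enone lactone with free primary alcohol at C14 | OCCC1(SCCCS1)CC2=C3C(=O)C[C@H]4OC(=O)[C@H](CC25OCCO5)[C@@H]34 | intermediate
20 | tricyclic enone lactone aldehyde (C14 as CHO) | O=CCC1(SCCCS1)CC2=C3C(=O)C[C@H]4OC(=O)[C@H](CC25OCCO5)[C@@H]34 | intermediate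
21 | tetracyclic hydroxy ketone: C14 on the β face of C10, C14–OH anti to C4, H4 β; C3 ketone, C9 dioxolane, C12 dithiane | O1CCOC12C[C@H]3C(=O)O[C@@H]4CC(=O)[C@@H]([C@@H]43)[C@]25CC6(SCCCS6)C[C@@H]5O | intermediate
22 | diol: C3 tertiary carbinol (CH3 β, OH α), free C14–OH | O1CCOC12C[C@H]3C(=O)O[C@@H]4C[C@](C)(O)[C@@H]([C@@H]43)[C@]25CC6(SCCCS6)C[C@@H]5O | intermediate
23 | O3,O14-bis(triethylsilyl) ether of 22 | O1CCOC12C[C@H]3C(=O)O[C@@H]4C[C@](C)(O[Si](CC)(CC)CC)[C@@H]([C@@H]43)[C@]25CC6(SCCCS6)C[C@@H]5O[Si](CC)(CC)CC | intermediate
24 | C9 ketone, bis-silyl ether, C12 dithiane | O=C1C[C@H]2C(=O)O[C@@H]3C[C@](C)(O[Si](CC)(CC)CC)[C@@H]([C@@H]32)[C@]14CC5(SCCCS5)C[C@@H]4O[Si](CC)(CC)CC | intermediate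
25 | C9 enol triflate (C8=C9) | FC(F)(F)S(=O)(=O)OC1=C[C@H]2C(=O)O[C@@H]3C[C@](C)(O[Si](CC)(CC)CC)[C@@H]([C@@H]32)[C@]14CC5(SCCCS5)C[C@@H]4O[Si](CC)(CC)CC | intermediate
26 | methyl acrylate | C=CC(=O)OC | starting material
27 | (E)-dienoate: methyl (E)-3-(ring A C9-yl)acrylate | COC(=O)/C=C/C1=C[C@H]2C(=O)O[C@@H]3C[C@](C)(O[Si](CC)(CC)CC)[C@@H]([C@@H]32)[C@]14CC5(SCCCS5)C[C@@H]4O[Si](CC)(CC)CC | intermediate
28 | isopropenylboronic acid pinacol ester | CC(=C)B1OC(C)(C)C(C)(C)O1 | starting material
29 | full side chain at C9 (C15 S), bis-silyl ether, C12 dithiane | C=C(C)[C@H](CC(=O)OC)C1=C[C@H]2C(=O)O[C@@H]3C[C@](C)(O[Si](CC)(CC)CC)[C@@H]([C@@H]32)[C@]14CC5(SCCCS5)C[C@@H]4O[Si](CC)(CC)CC | intermediate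
30 | diol dithiane (12-dithiane of the target) | C=C(C)[C@H](CC(=O)OC)C1=C[C@H]2C(=O)O[C@@H]3C[C@](C)(O)[C@@H]([C@@H]32)[C@]14CC5(SCCCS5)C[C@@H]4O | intermediate
31 | CNP0255095.1 | C=C(C)[C@H](CC(=O)OC)C1=C[C@H]2C(=O)O[C@@H]3C[C@](C)(O)[C@@H]([C@@H]32)[C@]12CC(=O)C[C@@H]2O | target

## Step count and risks

Total: 23 steps. Longest linear sequence: 22 steps (steps 1 to 8 and 10 to 23; step 9 prepares alkyne 13).

**Step 15 (key step).** Electron transfer to the enone may compete with ketyl formation, leading to 1,4-reduction or to expulsion of a C9 ketal oxygen from the electron-rich intermediate. Pinacol coupling and poor facial selectivity at C14 are further possibilities. Fallback: starting from 20, run an O-stannyl ketyl radical-chain cyclisation (Bu3SnH, AIBN, PhH, 80 °C). The tin radical adds to the aldehyde oxygen, the carbon radical closes 5-exo on C10, and the C4 radical abstracts hydrogen from the stannane, so no enolate or dianion is formed that could eject the ketal. Hydrolysis of the O–Sn bond on work-up returns to 21. This fallback makes no compound outside the list (F0).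

**Step 12.** Dehydration of the hindered tertiary aldol may stall, and forcing acid may open ring B by β-elimination or cleave the C9 ketal. Fallback: starting from 16, hydrolyse only the C3 ketal (PPTS, wet acetone, rt) and isolate diketone 17. Let it cyclise under pyrrolidinium acetate at rt to the C10 tertiary aldol F1, then dehydrate F1 under neutral conditions with Burgess reagent (PhH, 50 °C), which returns to 18.

**Step 21.** Facial selectivity may be poor if the chiral substrate and the ligand are mismatched. Competing 1,6-addition, protodeboronation, and base-induced migration of the C8=C9 bond into conjugation with C6 are also possible. Fallback: starting from 25, a Stille coupling with (E)-2-methyl-3-(tributylstannyl)prop-2-en-1-ol (Pd(PPh3)4, CuI, DMF, 50 °C) gives the dienyl allylic alcohol F2. A Johnson–Claisen rearrangement (MeC(OMe)3, cat. propionic acid, 110 °C) then forms the C15–CH2CO2Me bond and the isopropenyl group together and returns to 29. The C15 configuration would then rest on substrate control by the ring D silyl ether and would have to be established.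

**Step 18.** The silyl ethers may be lost before the hindered ketal hydrolyses, after which O3 would capture the C9 oxocarbenium ion. Fallback: starting from 23, open the dioxolane under aprotic conditions (TMSOTf, iPr2NEt, CH2Cl2, −20 °C) to the 2-(trimethylsilyloxy)ethyl enol ether F3. Brief treatment with oxalic acid in wet THF at 0 °C hydrolyses the enol ether and returns to 24.

## Further compounds

F0 | step 15 | none | none
F1 | step 12 | C10 tertiary aldol of 17 (C4–C10 bond formed, H4 β, C10–OH configuration open) | O1CCOC12C[C@H]3C(=O)O[C@@H]4CC(=O)[C@@H]([C@@H]43)C2(O)CC5(SCCCS5)CCO[Si](c6ccccc6)(c7ccccc7)C(C)(C)C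
F2 | step 21 | dienyl allylic alcohol: (E)-3-hydroxy-2-methylprop-1-en-1-yl group on C9 of the bis-silyl ether dithiane | OC/C(C)=C/C1=C[C@H]2C(=O)O[C@@H]3C[C@](C)(O[Si](CC)(CC)CC)[C@@H]([C@@H]32)[C@]14CC5(SCCCS5)C[C@@H]4O[Si](CC)(CC)CC
F3 | step 18 | C9 2-(trimethylsilyloxy)ethyl enol ether (C8=C9) of the bis-silyl ether dithiane | C[Si](C)(C)OCCOC1=C[C@H]2C(=O)O[C@@H]3C[C@](C)(O[Si](CC)(CC)CC)[C@@H]([C@@H]32)[C@]14CC5(SCCCS5)C[C@@H]4O[Si](CC)(CC)CC
A1 | alternative 1 | spiro cyclohexene carboxylic acid (rings A and D) | CC(C)(C)[Si](C)(C)OCC1=C[C@@H](COCc2ccccc2)[C@H](C(OC)OC)[C@H](C(=O)O)[C@]13CC4(OCCO4)C[C@@H]3O[Si](C)(C)C(C)(C)C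
A2 | alternative 2 | spiro hydrindanone silyl enol ether (rings A, C and D) | C1C=C(O[Si](C)(C)C(C)(C)C)[C@@H]2C3(OCCO3)CC(=O)[C@@H]2[C@]12CC3(OCCO3)CC2=O
A3 | alternative 3 | cis-2-oxabicyclo[3.3.0]octane-3,7-dione carrying ring D at C6 | O=C1O[C@@H]2CC(=O)[C@@H]([C@@H]2C1)[C@@]3(CC(=O)OC)CC4(OCCO4)C[C@@H]3O[Si](C)(C)C(C)(C)C
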